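**Plan**
Cuts: first the depside ester bond between O-5' of ring B and the ring A carbonyl. Next the two aryl–CHO bonds (C3–CHO and C3'–CHO), and last C1'–C2' and C5'–C6' of ring B.
Enabling feature: in ring B (C1' carries CO2H), O-2' and O-5' are para. The C1'/C6' edge (carboxyl and methyl carbons) is a but-2-ynoate. The C3'/C4' edge (CH and C–O) is C3/C4 of a tetronate-derived furan, and O-5' is the furan ring oxygen. Ring B is therefore a bridge-opened furan–alkyne cycloadduct.
Forward, ring B: tetronic acid gives the benzyl tetronate and then the silyloxyfuran. Cycloaddition with benzyl but-2-ynoate and bridge opening build ring B, which is formylated at its only free carbon.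
Forward, ring A: it comes intact from orsellinic acid (benzyl ester, 4-O-methyl, 3-formyl, free acid) and is joined to the free 5'-hydroxyl. One hydrogenolysis ends the route.
The three oxygens of ring B differ by origin: O-5' is free, O-2' is chelated, O-4' is benzylated. The target is achiral, and the bridgehead centres of the cycloadduct are transient.

Key step: step 4

Remark: unprimed locants refer to ring A (C1 bears the depside carbonyl) and primed locants to ring B. Furan 4 is hydrolytically labile and is assumed to be used directly after its preparation.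

**Step 1**
Reactants: 1 tetronic acid; 2 benzyl alcohol
Product: 3 4-(benzyloxy)furan-2(5H)-one (benzyl tetronate)
Conditions: p-TsOH·H2O (cat.), PhMe, Dean–Stark, reflux
Reagents that add atoms: none
Why: Acid-catalysed enol etherification of the vinylogous acid (a vinylogous Fischer esterification) with azeotropic removal of water is the standard route to alkyl tetronates, and only the C4 oxygen can react this way.

**Step 2**
Reactants: 3 4-(benzyloxy)furan-2(5H)-one
Product: 4 4-(benzyloxy)-2-(trimethylsilyloxy)furan
Conditions: Me3SiOSO2CF3, Et3N, CH2Cl2, 0 °C; pentane, filtration under Ar; used at once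
Reagents that add atoms: trimethylsilyl triflate, C[Si](C)(C)OS(=O)(=O)C(F)(F)F
Why: Soft enolisation of a butenolide (O-silylation of the lactone carbonyl, then amine deprotonation at C5) is the standard silyloxyfuran synthesis and is driven by the gain of furan aromaticity.

**Step 3**
Reactants: 5 but-2-ynoic acid
Product: 6 benzyl but-2-ynoate
Conditions: BnBr, K2CO3, DMF, rt
Reagents that add atoms: benzyl bromide, BrCc1ccccc1
Why: SN2 alkylation of the carboxylate is a routine esterification, and the carbonate base at room temperature should be too weak to isomerise the ynoate to the allenoate.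

**Step 4**
Reactants: 4 4-(benzyloxy)-2-(trimethylsilyloxy)furan; 6 benzyl but-2-ynoate
Product: 9 benzyl 4-(benzyloxy)-2,5-dihydroxy-6-methylbenzoate, via oxanorbornadiene cycloadduct 7 (not isolated), via 2'-O-trimethylsilyl hydroquinone 8 (not isolated)
Conditions: 4 (2 equiv), PhMe (concentrated), sealed tube, Ar, 120 °C; then 1 M HCl, THF, 0 °C to rt
Reagents that add atoms: none
Why: The furan is a ring-locked s-cis 1,1,3-trioxygenated diene and should add to the ynoate in a normal-electron-demand, concerted but strongly asynchronous Diels–Alder reaction, furan C5 bonding first to the methyl-bearing β-carbon (C5'–C6') and furan C2 to the α-carbon (C1'–C2') to give 7. In 7 the bridge C–O bond at the silyloxy-bearing bridgehead ionises, because the cation is an oxocarbenium ion that the benzyloxy group stabilises further through the adjacent double bond, loss of the proton at the other bridgehead aromatises the ring to 8, and dilute acid takes off the silyl group. The closest known reactions are the additions of 2-silyloxy- and 2-alkoxyfurans to acetylenic esters, which open spontaneously to hydroquinone derivatives, and the thermal additions of acyclic 1,1,3-trioxygenated butadienes to β-alkyl ynoates, which give orsellinates with the same orientation. The six-membered carbocycle of ring B closes by intermolecular (4+2) cycloaddition, both σ-bonds arising in the one event, and the five-membered heterocycle disappears when the bridge opens. The two bridgehead stereocentres of 7 arise as a racemate, are tied to each other by the bicyclic frame and are erased on aromatisation, so none needs control. The one selectivity required is orientation, and it is secured because the 2-silyloxy group (through the diene) and the 4-benzyloxy group (directly) both raise the HOMO coefficient at C5 while the ester places the largest LUMO coefficient on the β-carbon; the second equivalent of 4 allows for silyl transfer to the phenol that is set free.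

**Step 5**
Reactants: 9 benzyl 4-(benzyloxy)-2,5-dihydroxy-6-methylbenzoate
Product: 10 benzyl 4-(benzyloxy)-3-formyl-2,5-dihydroxy-6-methylbenzoate
Conditions: MgCl2 (anhydrous), Et3N, (CH2O)n, MeCN, Ar, reflux; 1 M HCl work-up
Reagents that add atoms: paraformaldehyde (source of formaldehyde), C=O
Why: In the Casnati–Skattebøl ortho-formylation the magnesium phenoxide of the 2'-hydroxyl delivers formaldehyde to the neighbouring carbon, C3' is the only unsubstituted position of the ring, and the absence of a strong Lewis acid spares the benzyl ether and ester.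

**Step 6**
Reactants: 11 orsellinic acid
Product: 12 benzyl 2,4-dihydroxy-6-methylbenzoate (benzyl orsellinate)
Conditions: BnBr, KHCO3, DMF, rt
Reagents that add atoms: benzyl bromide, BrCc1ccccc1
Why: Carboxylate alkylation with a hydrogen carbonate base ionises only the acid, so both phenols stay free, and the low temperature avoids decarboxylation.

**Step 7**
Reactants: 12 benzyl 2,4-dihydroxy-6-methylbenzoate
Product: 13 benzyl 2-hydroxy-4-methoxy-6-methylbenzoate
Conditions: MeI (1 equiv), K2CO3, acetone, reflux
Reagents that add atoms: methyl iodide, CI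
Why: In this Williamson etherification the 2-hydroxyl is hydrogen-bonded to the ester carbonyl and is much the poorer nucleophile, so one equivalent of MeI should go to the 4-hydroxyl.

**Step 8**
Reactants: 13 benzyl 2-hydroxy-4-methoxy-6-methylbenzoate
Product: 14 benzyl 3-formyl-2-hydroxy-4-methoxy-6-methylbenzoate
Conditions: MgCl2 (anhydrous), Et3N, (CH2O)n, MeCN, reflux; 1 M HCl work-up
Reagents that add atoms: paraformaldehyde (source of formaldehyde), C=O
Why: The Casnati–Skattebøl formylation acts strictly ortho to the phenol, C3 is the only free ortho position, and C5 should therefore stay untouched.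

**Step 9**
Reactants: 14 benzyl 3-formyl-2-hydroxy-4-methoxy-6-methylbenzoate
Product: 15 3-formyl-2-hydroxy-4-methoxy-6-methylbenzoic acid
Conditions: H2 (1 atm), 10% Pd/C, EtOAc, rt, stopped after one equivalent of H2
Reagents that add atoms: none
Why: Catalytic hydrogenolysis of a benzyl ester is far faster than reduction of a chelated, electron-rich aryl aldehyde, which is why this deprotection is routine for formyl-bearing lichen acids.

**Step 10**
Reactants: 15 3-formyl-2-hydroxy-4-methoxy-6-methylbenzoic acid; 10 benzyl 4-(benzyloxy)-3-formyl-2,5-dihydroxy-6-methylbenzoate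
Product: 17 benzyl 4-(benzyloxy)-3-formyl-5-[(3-formyl-2-hydroxy-4-methoxy-6-methylbenzoyl)oxy]-2-hydroxy-6-methylbenzoate, via acyl trifluoroacetate 16 (not isolated)
Conditions: (CF3CO)2O, PhMe, 0 °C to rt; aq. NaHCO3 work-up
Reagents that add atoms: none
Why: The trifluoroacetic anhydride (mixed-anhydride) esterification is the classical depside coupling and suits a hindered electron-rich acid because 16 reacts with acylium character, while the 5'-hydroxyl is the only phenol not locked in a hydrogen bond to a carbonyl group and ring B has no free carbon left for C-acylation.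

**Step 11**
Reactants: 17 benzyl 4-(benzyloxy)-3-formyl-5-[(3-formyl-2-hydroxy-4-methoxy-6-methylbenzoyl)oxy]-2-hydroxy-6-methylbenzoate
Product: 18 target
Conditions: H2 (1 atm), 10% Pd/C, EtOAc, rt, stopped after two equivalents of H2
Reagents that add atoms: none
Why: Neutral catalytic hydrogenolysis removes the benzyl ester and the aryl benzyl ether together, should leave the depside ester, the methyl ether and both chelated aldehydes alone, and offers no base or acid to move the acyl group from O-5' to O-4'.

**Compound list**
1 | tetronic acid (furan-2,4(3H,5H)-dione) | O=C1COC(=O)C1 | starting material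
2 | benzyl alcohol | OCc1ccccc1 | starting material
3 | 4-(benzyloxy)furan-2(5H)-one | O=C1C=C(OCc2ccccc2)CO1 | intermediate
4 | 4-(benzyloxy)-2-(trimethylsilyloxy)furan | C[Si](C)(C)Oc1cc(OCc2ccccc2)co1 | intermediate
5 | but-2-ynoic acid | CC#CC(=O)O | starting material
6 | benzyl but-2-ynoate | CC#CC(=O)OCc1ccccc1 | intermediate
7 | benzyl 5-(benzyloxy)-3-methyl-1-(trimethylsilyloxy)-7-oxabicyclo[2.2.1]hepta-2,5-diene-2-carboxylate (racemic, formed in the flask) | C[Si](C)(C)OC12OC(C(C)=C1C(=O)OCc1ccccc1)C(OCc1ccccc1)=C2 | intermediate
8 | benzyl 4-(benzyloxy)-5-hydroxy-6-methyl-2-(trimethylsilyloxy)benzoate (formed in the flask) | Cc1c(O)c(OCc2ccccc2)cc(O[Si](C)(C)C)c1C(=O)OCc1ccccc1 | intermediate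
9 | benzyl 4-(benzyloxy)-2,5-dihydroxy-6-methylbenzoate | Cc1c(O)c(OCc2ccccc2)cc(O)c1C(=O)OCc1ccccc1 | intermediate
10 | benzyl 4-(benzyloxy)-3-formyl-2,5-dihydroxy-6-methylbenzoate | Cc1c(O)c(OCc2ccccc2)c(C=O)c(O)c1C(=O)OCc1ccccc1 | intermediate
11 | orsellinic acid (2,4-dihydroxy-6-methylbenzoic acid) | Cc1cc(O)cc(O)c1C(=O)O | starting material
12 | benzyl 2,4-dihydroxy-6-methylbenzoate | Cc1cc(O)cc(O)c1C(=O)OCc1ccccc1 | intermediate
13 | benzyl 2-hydroxy-4-methoxy-6-methylbenzoate | COc1cc(C)c(C(=O)OCc2ccccc2)c(O)c1 | intermediate
14 | benzyl 3-formyl-2-hydroxy-4-methoxy-6-methylbenzoate | COc1cc(C)c(C(=O)OCc2ccccc2)c(O)c1C=O | intermediate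
15 | 3-formyl-2-hydroxy-4-methoxy-6-methylbenzoic acid | COc1cc(C)c(C(=O)O)c(O)c1C=O | intermediate
16 | 3-formyl-2-hydroxy-4-methoxy-6-methylbenzoic trifluoroacetic anhydride (formed in the flask) | COc1cc(C)c(C(=O)OC(=O)C(F)(F)F)c(O)c1C=O | intermediate
17 | benzyl 4-(benzyloxy)-3-formyl-5-[(3-formyl-2-hydroxy-4-methoxy-6-methylbenzoyl)oxy]-2-hydroxy-6-methylbenzoate | COc1cc(C)c(C(=O)Oc2c(C)c(C(=O)OCc3ccccc3)c(O)c(C=O)c2OCc2ccccc2)c(O)c1C=O | intermediate
18 | 3-formyl-5-[(3-formyl-2-hydroxy-4-methoxy-6-methylbenzoyl)oxy]-2,4-dihydroxy-6-methylbenzoic acid | COc1cc(C)c(C(=O)Oc2c(C)c(C(=O)O)c(O)c(C=O)c2O)c(O)c1C=O | target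

**Step count**
- Total step count: 11.
- Longest linear sequence: 6 steps (1, 2, 4, 5, 10, 11 from tetronic acid). The ring A branch (6, 7, 8, 9, 10, 11 from orsellinic acid) is equally long.

**Steps most likely to fail**

Step 4. The cycloaddition may be too slow for a β-methyl ynoate that carries only one acceptor. Protodesilylation of the furan, or an open-chain vinylogous Michael addition without ring closure, could then take over.
- The fallback makes ring B from an existing arene and sets out from 12.
- BnBr (1 equiv) and K2CO3 in acetone etherify the non-chelated 4-hydroxyl to give benzyl 4-(benzyloxy)-2-hydroxy-6-methylbenzoate F1.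
- An Elbs persulfate oxidation (K2S2O8, aq. KOH, pyridine, 0 °C to rt) then oxygenates C5, the position para to the phenolate. This gives potassium 6-(benzyloxy)-3-[(benzyloxy)carbonyl]-4-hydroxy-2-methylphenyl sulfate F2.
- Warming F2 with dilute HCl hydrolyses the sulfate, and the route is rejoined at 9.

Step 10. Acylation of the 5'-hydroxyl, which is flanked on both sides, may be slow. Self-condensation of the acid through its own phenol, or loss of site selectivity, could then compete.
- The fallback masks the ring A phenol and uses an acid chloride. It sets out from 15.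
- Allyl bromide and KHCO3 in DMF give allyl 3-formyl-2-hydroxy-4-methoxy-6-methylbenzoate F3.
- BnBr and K2CO3 in DMF at 60 °C give allyl 2-(benzyloxy)-3-formyl-4-methoxy-6-methylbenzoate F4.
- A Tsuji–Trost deallylation (Pd(PPh3)4 cat., 4-MeC6H4SO2Na, THF/MeOH, then acidification) gives 2-(benzyloxy)-3-formyl-4-methoxy-6-methylbenzoic acid F5.
- (COCl)2 with catalytic DMF in CH2Cl2 gives 2-(benzyloxy)-3-formyl-4-methoxy-6-methylbenzoyl chloride F6.
- F6 acylates 10 (Et3N, DMAP, CH2Cl2) to give benzyl 4-(benzyloxy)-5-{[2-(benzyloxy)-3-formyl-4-methoxy-6-methylbenzoyl]oxy}-3-formyl-2-hydroxy-6-methylbenzoate F7.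
- Hydrogenolysis of F7 under the conditions of step 11 removes all three benzyl groups, and the route is rejoined at 18.

Step 5. The hydroquinone may be oxidised under the basic conditions. The formylation may also stall because the salicylate ester ties up the magnesium phenoxide.
- The fallback reverses the order of events and sets out from 9.
- Compound 9 is coupled with 15 under the conditions of step 10 (by way of 16). This gives benzyl 4-(benzyloxy)-5-[(3-formyl-2-hydroxy-4-methoxy-6-methylbenzoyl)oxy]-2-hydroxy-6-methylbenzoate F8.
- A Rieche formylation (TiCl4, Cl2CHOMe, CH2Cl2, −78 to 0 °C) then attacks C3'. This carbon lies next to the titanium-bound 2'-phenoxide and belongs to the more electron-rich ring, since ring A already carries two carbonyl groups.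
- The route is rejoined at 17.

**Further compounds**
F1 | step 4 | benzyl 4-(benzyloxy)-2-hydroxy-6-methylbenzoate | Cc1cc(OCc2ccccc2)cc(O)c1C(=O)OCc1ccccc1
F2 | step 4 | potassium 6-(benzyloxy)-3-[(benzyloxy)carbonyl]-4-hydroxy-2-methylphenyl sulfate | Cc1c(OS(=O)(=O)[O-])c(OCc2ccccc2)cc(O)c1C(=O)OCc1ccccc1.[K+]
F3 | step 10 | allyl 3-formyl-2-hydroxy-4-methoxy-6-methylbenzoate | COc1cc(C)c(C(=O)OCC=C)c(O)c1C=O
F4 | step 10 | allyl 2-(benzyloxy)-3-formyl-4-methoxy-6-methylbenzoate | COc1cc(C)c(C(=O)OCC=C)c(OCc2ccccc2)c1C=O
F5 | step 10 | 2-(benzyloxy)-3-formyl-4-methoxy-6-methylbenzoic acid | COc1cc(C)c(C(=O)O)c(OCc2ccccc2)c1C=O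
F6 | step 10 | 2-(benzyloxy)-3-formyl-4-methoxy-6-methylbenzoyl chloride | COc1cc(C)c(C(Cl)=O)c(OCc2ccccc2)c1C=O
F7 | step 10 | benzyl 4-(benzyloxy)-5-{[2-(benzyloxy)-3-formyl-4-methoxy-6-methylbenzoyl]oxy}-3-formyl-2-hydroxy-6-methylbenzoate | COc1cc(C)c(C(=O)Oc2c(C)c(C(=O)OCc3ccccc3)c(O)c(C=O)c2OCc2ccccc2)c(OCc2ccccc2)c1C=O
F8 | step 5 | benzyl 4-(benzyloxy)-5-[(3-formyl-2-hydroxy-4-methoxy-6-methylbenzoyl)oxy]-2-hydroxy-6-methylbenzoate | COc1cc(C)c(C(=O)Oc2c(C)c(C(=O)OCc3ccccc3)c(O)cc2OCc2ccccc2)c(O)c1C=O
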